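## Retrosynthetic overview

1. Disconnect the C1 ester (Yamaguchi) into the 1β-hydroxy core and (2E,4S)-2,4-dimethyloct-2-enoic acid. The acid comes from an Evans alkylation followed by an HWE reaction.
2. The α-methylene aldehyde comes from a C7 allyl group (Lemieux–Johnson cleavage, then α-methylenation). The C15 acid comes from a C4 methoxymethylene enol ether (hydrolysis, then Pinnick oxidation).
3. C1-β-OH comes from γ-oxygenation of the enone dienolate, analogous to 6β-hydroxylation of Δ4-3-keto steroids. C7 comes from kinetic α′-alkylation.
4. Both rings are already present in (S)-Wieland–Miescher ketone, so no ring is built. Its C1 ketone becomes C4 and its enone is the C8/C9/C10 enone of the target.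

**Assumptions.** From the SMILES, the C1-O and C4-CO₂H are cis to the C5 methyl (β), and the C7 substituent is trans (α). (S)-Wieland–Miescher ketone carries the required C5 configuration, checked against the target SMILES.

## Route

**Step 1**
Reactants: 1 (R)-4-benzyl-3-propionyloxazolidin-2-one; 2 1-iodobutane
Product: 3 (R)-4-benzyl-3-[(S)-2-methylhexanoyl]oxazolidin-2-one
Conditions: NaHMDS, THF, –78 °C; then 2, –78 → –30 °C
Reagents that add atoms: 1-iodobutane, CCCCI
Why: Evans asymmetric enolate alkylation; the chelated Z-enolate is attacked anti to the benzyl group, and the (R)-auxiliary gives the (2S) centre, which becomes C4′ of the side chain.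

**Step 2**
Reactants: 3
Product: 4 (S)-2-methylhexan-1-ol
Conditions: LiBH₄, H₂O (1 equiv), Et₂O, 0 °C
Reagents that add atoms: none
Why: Hydride cleaves the imide reductively without touching the α-stereocentre, and the auxiliary is recovered.

**Step 3**
Reactants: 4
Product: 5 (S)-2-methylhexanal
Conditions: Dess–Martin periodinane, NaHCO₃, CH₂Cl₂, 0 °C; use crude at once
Reagents that add atoms: none
Why: Buffered DMP oxidation to the aldehyde avoids enolization of the α-branched aldehyde.

**Step 4**
Reactants: 5; 6 triethyl 2-phosphonopropionate
Product: 7 ethyl (2E,4S)-2,4-dimethyloct-2-enoate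
Conditions: 6, LiCl, DBU, MeCN, 0 °C → rt
Reagents that add atoms: triethyl 2-phosphonopropionate, CCOC(=O)C(C)P(=O)(OCC)OCC
Why: Masamune–Roush Horner–Wadsworth–Emmons olefination gives the trisubstituted (E)-enoate, and the mild base does not epimerize C4′.

**Step 5**
Reactants: 7
Product: 8 (2E,4S)-2,4-dimethyloct-2-enoic acid
Conditions: LiOH, THF/MeOH/H₂O, 60 °C
Reagents that add atoms: lithium hydroxide [Li+].[OH-]; water O
Why: Saponification gives the free acid; γ-deprotonation is not possible with hydroxide, so both the E-alkene and the C4′ centre are retained.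

**Step 6**
Reactants: 9 (S)-Wieland–Miescher ketone; 10 (methoxymethyl)triphenylphosphonium chloride
Product: 11 C4 methoxymethylene enol ether of 9 (E/Z mixture), enone intact
Conditions: 10, KOt-Bu, THF, 0 °C → rt
Reagents that add atoms: (methoxymethyl)triphenylphosphonium chloride, COC[P+](c1ccccc1)(c1ccccc1)c1ccccc1.[Cl-]
Why: Wittig methoxymethylenation is chemoselective for the saturated C4 ketone because the enone carbonyl is deactivated. It creates no stereocentre, and the enol ether is a base-stable masked aldehyde that also removes the C4 ketone as an enolization site.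

**Step 7**
Reactants: 11
Product: 12 1β-hydroxy enone (C1 axial OH, cis to the C5 methyl)
Conditions: KOt-Bu, O₂ (1 atm), P(OEt)₃, THF/t-BuOH, –20 → 0 °C
Reagents that add atoms: dioxygen, O=O
Why: Gardner-type oxygenation of the thermodynamic extended dienolate occurs at the γ-carbon C1, and P(OEt)₃ reduces the hydroperoxide in situ. Axial attack from the β face sets C1, by analogy with 6β-functionalization of Δ4-3-keto steroids (same A/B topology), where the stereoelectronic axial preference outweighs the syn-axial methyl.

**Step 8**
Reactants: 12; 13 allyl bromide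
Product: 14 7α-allyl-1β-hydroxy enol ether
Conditions: LDA (2.3 equiv), THF, –78 °C; then 13, DMPU, –78 → –20 °C
Reagents that add atoms: allyl bromide, C=CCBr
Why: The lithium alkoxide acts as an in-situ protecting group, and LDA forms the kinetic cross-conjugated α′-enolate at C7. C-Alkylation occurs from the α face, anti to the axial C5 methyl, giving the equatorial 7α-allyl group. Any C7 epimer equilibrates later to this thermodynamic isomer.

**Step 9**
Reactants: 14; 8
Product: 15 1β-[(2E,4S)-2,4-dimethyloct-2-enoyl] ester of 14
Conditions: 8, 2,4,6-Cl₃C₆H₂COCl, Et₃N, THF; then 14, DMAP, toluene, 60 °C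
Reagents that add atoms: none (acid 8 is the listed reactant; the trichlorobenzoyl group is not retained)
Why: Yamaguchi esterification acylates the hindered axial alcohol through the mixed anhydride with retention at C1. It is done after the LDA step so the dienoate is never exposed to strong base.

**Step 10**
Reactants: 15
Product: 16 4β-formyl compound (CHO equatorial, cis to the C5 methyl)
Conditions: 1 M aq HCl, THF, rt, short reaction time
Reagents that add atoms: water, O
Why: Enol-ether hydrolysis. Kinetic axial protonation at C4 from the α face, anti to the C5 methyl, puts the CHO equatorial and β, setting C4. The enone, allyl group and ester survive.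

**Step 11**
Reactants: 16
Product: 17 carboxylic acid (C15 acid, C7 allyl)
Conditions: NaClO₂, NaH₂PO₄, 2-methyl-2-butene, t-BuOH/H₂O, rt
Reagents that add atoms: sodium chlorite, [Na+].[O-]Cl=O
Why: Pinnick oxidation is mild enough not to epimerize C4, and the alkene scavenger protects the alkenes.

**Step 12**
Reactants: 17
Product: 18 keto aldehyde (C7 CH₂CHO)
Conditions: OsO₄ (cat.), 2,6-lutidine, NaIO₄, dioxane/H₂O, rt
Reagents that add atoms: sodium periodate, [Na+].[O-]I(=O)(=O)=O
Why: Lemieux–Johnson cleavage is selective for the monosubstituted allyl alkene over the electron-poor enone and dienoate. The sensitive keto aldehyde is used directly.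

**Step 13**
Reactants: 18; 19 formaldehyde
Product: 20 integric acid
Conditions: 37% aq. HCHO, pyrrolidine (10 mol%), propionic acid (10 mol%), THF, 0 °C → rt
Reagents that add atoms: formaldehyde, C=O
Why: Amine-catalysed Mannich condensation and elimination (α-methylenation) converts the CH₂CHO into the 2-substituted acrolein. The reversible enolization lets C7 settle at the thermodynamic α-equatorial configuration.

## Compound list

| No. | Name | SMILES | Role |
|---|---|---|---|
| 1 | (R)-4-benzyl-3-propionyloxazolidin-2-one | CCC(=O)N1C(=O)OC[C@H]1Cc1ccccc1 | starting material |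
| 2 | 1-iodobutane | CCCCI | starting material |
| 3 | (R)-4-benzyl-3-[(S)-2-methylhexanoyl]oxazolidin-2-one | CCCC[C@H](C)C(=O)N1C(=O)OC[C@H]1Cc1ccccc1 | intermediate |
| 4 | (S)-2-methylhexan-1-ol | CCCC[C@H](C)CO | intermediate |
| 5 | (S)-2-methylhexanal | CCCC[C@H](C)C=O | intermediate |
| 6 | triethyl 2-phosphonopropionate | CCOC(=O)C(C)P(=O)(OCC)OCC | starting material |
| 7 | ethyl (2E,4S)-2,4-dimethyloct-2-enoate | CCOC(=O)/C(C)=C/[C@@H](C)CCCC | intermediate |
| 8 | (2E,4S)-2,4-dimethyloct-2-enoic acid | OC(=O)/C(C)=C/[C@@H](C)CCCC | intermediate |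
| 9 | (S)-Wieland–Miescher ketone | C[C@]12CCC(=O)C=C1CCCC2=O | starting material |
| 10 | (methoxymethyl)triphenylphosphonium chloride | COC[P+](c1ccccc1)(c1ccccc1)c1ccccc1.[Cl-] | starting material |
| 11 | C4 methoxymethylene enol ether of 9 (E/Z) | C[C@]12CCC(=O)C=C1CCCC2=COC | intermediate |
| 12 | 1β-hydroxy enone enol ether | C[C@]12CCC(=O)C=C1[C@H](O)CCC2=COC | intermediate |
| 13 | allyl bromide | C=CCBr | starting material |
| 14 | 7α-allyl-1β-hydroxy enol ether | C[C@]12C[C@@H](CC=C)C(=O)C=C1[C@H](O)CCC2=COC | intermediate |
| 15 | 1β-dienoate ester, C4 enol ether | C[C@]12C[C@@H](CC=C)C(=O)C=C1[C@H](OC(=O)/C(C)=C/[C@@H](C)CCCC)CCC2=COC | intermediate |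
| 16 | 4β-formyl ester | C[C@]12C[C@@H](CC=C)C(=O)C=C1[C@H](OC(=O)/C(C)=C/[C@@H](C)CCCC)CC[C@@H]2C=O | intermediate |
| 17 | 4β-carboxylic acid, 7α-allyl | C[C@]12C[C@@H](CC=C)C(=O)C=C1[C@H](OC(=O)/C(C)=C/[C@@H](C)CCCC)CC[C@@H]2C(=O)O | intermediate |
| 18 | 7α-(2-oxoethyl) keto acid | C[C@]12C[C@@H](CC=O)C(=O)C=C1[C@H](OC(=O)/C(C)=C/[C@@H](C)CCCC)CC[C@@H]2C(=O)O | intermediate |
| 19 | formaldehyde | C=O | starting material |
| 20 | integric acid | C=C(C=O)[C@@H]1C[C@@]2(C)C(=CC1=O)[C@H](OC(=O)/C(C)=C/[C@@H](C)CCCC)CC[C@@H]2C(=O)O | target |

## Totals

- Total steps: 13 (5 for the side-chain acid, 8 for the core and coupling).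
- Longest linear sequence: 10 steps (1–5, then 9–13). From (S)-Wieland–Miescher ketone it is 8 steps (6–13).

## Three steps most likely to fail

1. **Step 7, γ-hydroxylation.** Regiochemistry (γ versus α or α′) and the β-axial stereochemistry are the main risks, and over-oxidation to the ene-dione is possible.
   - Fallback: protect C4 as its dioxolane instead of the enol ether, make the TBS silyl dienol ether, and oxidize it with DMDO. Invert any 1α-alcohol by Mitsunobu esterification with acid 8, which also replaces step 9.
2. **Step 8, dianion allylation.** O- versus C-alkylation, α′ versus γ selectivity and dialkylation are all possible problems.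
   - Fallback: protect C1-OH as its TBS ether, alkylate the monoanion, and remove the TBS group with TBAF before step 9.
3. **Step 13, α-methylenation.** The keto aldehyde can epimerize at C7, polymerize, or add the amine to the product enal.
   - Fallback: drop steps 8, 12 and 13. Install a C7 isopropenyl group by Pd-catalysed α′-alkenylation with 2-bromopropene, carry it through, and finish with SeO₂/t-BuOOH allylic oxidation to the enal.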